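A flat target curve tempts one to call a flask finished, yet flatness says that making stopped and not what stopped it. This flask shows two peaks, target and starting material, and the epsilon run is the flask itself, followed so far.

- epsilon: starting material 0.013 M; second substrate 0.026 M; capture agent 3.9 mM; free catalyst 13 µM; temperature 110 °C; the very flask that is asked about, followed so far
- flask: starting material 0.013 M; second substrate 0.0260 M; capture agent 3.90 mM; free catalyst 13 µM; temperature 110 °C; time 5.0 h

epsilon run (percent of the starting material charged)

| time / h | target / % | starting material / % |
|---|---|---|
| 0.833 | 9.1 | 92.4 |
| 1.50 | 15.4 | 86.3 |
| 2.50 | 17.2 | 83.5 |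
| 3.00 | 17.4 | 84.3 |

(scatter of a reading: 1 percentage point)

- maple: change nothing and wait 1.5 h more
- oak: at 5.0 h raise the temperature by 10 K, then wait 1.5 h
- birch: at 5.0 h add free catalyst, 100% of the amount charged, then wait 1.5 h
- larch: at 5.0 h take out 90% of the target then present, then wait 1.5 h

- what is taken out of target is counted as made
- the earlier runs do not show what temperature does; that part of a forecast is a guess
- additions bring no volume worth counting

- target, in percent of the starting material first charged, at 5.0 h
- which option adds most target ("none" when 2 percentage points or less is all one gets) (maple / oak / birch / larch / none)
- target present, with what was taken out counted in, in percent of the starting material first charged, after oak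
- target present, with what was taken out counted in, in percent of the starting material first charged, after larch

In this flask, the target readings level at 17.3%, the mean of the last two, and the starting material reads 84.3% at 3.00 h. So feed remains, and the forecast and I dispute what stopped the making.

I hold that the catalyst dies on a clock. The first reading, at 0.833 h, shows target at half that plateau. I call this time the working half-life of the catalyst, the time in which the rate of making target falls to half. It is a reading, with the scatter of the points behind it. Then 5.0 h is 6.00 half-lives, which puts target at 17.0%. Fresh catalyst equal to the charge restarts the clock. In 1.5 h it adds 12 percentage points, more than the 2 points required, so I say birch.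

The forecast holds that something was used up. The capture agent is charged at 30.0% of the starting material, and on the forecast's guess of 2 capture agent per target it would be exhausted near 15% target. The bend favours this view, since my curve gives 12.3% at 1.50 h, 3.1 points below the reading. In its words, “extra catalyst is swamped by excess poison”. It gives 17.6% now, none as best, 18.5% after oak and 18.2% after larch.

The flask gives 18.9% at 5.0 h, 19.6% after oak and 19.4% after larch.

    starting material + free catalyst ⇌ catalyst intermediate A (K = 800 M⁻¹, k = 270 M⁻¹ min⁻¹, Ea = 68.0 kJ mol⁻¹, ΔH = −28.0 kJ mol⁻¹)
    catalyst intermediate A → free catalyst + target (k = 130 min⁻¹, Ea = 90.0 kJ mol⁻¹)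
    catalyst intermediate A + capture agent → trapped intermediate (k = 170 M⁻¹ min⁻¹, Ea = 68.0 kJ mol⁻¹)
    second substrate + free catalyst ⇌ catalyst intermediate B (K = 14.0 M⁻¹, k = 12000 M⁻¹ min⁻¹, Ea = 58.0 kJ mol⁻¹, ΔH = 3.00 kJ mol⁻¹)
    catalyst intermediate B → free catalyst + second product (k = 4.90 min⁻¹, Ea = 98.0 kJ mol⁻¹)
    (constants at 110 °C)

The best option is birch, which adds 12 points. The forecast's none holds for the options that add no catalyst: maple, oak and larch add 0.43 points, 0.63 points and 0.43 points, each less than 2 points. In the flask at 5.00 h, the trapped intermediate, an off-cycle form, holds 96.4% of the catalyst charged, while 99.7% of the capture agent's own charge is left. A neighbour flask has 4.00 times the catalyst charge. With the half-life of 0.833 h, the plateau scaled by that factor gives 68.1% at 5.0 h, and that neighbour flask stands at 68.1%, but its free catalyst is 10.7% of its charge, more than the 1.56% that 6.00 half-lives leave.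

The earlier runs and the new flask were computed with constants of no real substance, noise included.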